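**Analysis of the target**

The target 22 is built from two carbocycles joined by one methylene group. Ring A is a cyclohexa-2,4-dien-1-one, the dearomatised form of an acylphloroglucinol: C1 is the ring ketone, C2 carries the (R)-2-methylbutanoyl group, C3 and C5 are enolic C–OH carbons, C4 carries the linker and C6 is a quaternary carbon with a methyl and a prenyl group. Ring B is a cyclopentane with three contiguous stereocentres: C1′ (R) bears the CH2 linker, C2′ (S) is a tertiary carbinol with a methyl group, and C5′ (S) bears an isopropenyl group. The C1′ and C5′ substituents are trans and the C2′ hydroxyl is cis to the linker. The two remaining stereocentres stand alone. C6 (R) is insulated from ring B by the linker and a planar enol carbon, so ring B cannot be expected to control it, and the α-carbon of the acyl chain (R) is epimerisable. The tertiary alcohol and the 1,1-disubstituted alkene both ionise in acid and can be captured by a neighbouring ring A oxygen; the enolised β-triketone is acidic, chelating and easily over-alkylated. The difficulties are the absolute and relative configuration of the ring B triad and the face-selective creation of the remote quaternary carbon on a fully substituted ring. The strategy rests on one correspondence: C5′, C1′ and C2′ of ring B are the β-carbon, the α-carbon and the carbonyl carbon of cyclopent-2-en-1-one 8. The trans vicinal pair is therefore the signature of a conjugate addition followed by capture of the enolate, and C2′ is a ketone waiting for a methyl group.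

**Retrosynthetic reasoning**

C6–prenyl bond (22 to 21). C6 is the only sp3 carbon of ring A, and removing the prenyl group restores a fully substituted aromatic acylphloroglucinol, 21. All earlier chemistry on ring A can then be aromatic chemistry. The forward reaction has to alkylate the methyl-bearing ring carbon, not the linker-bearing one or oxygen, and has to choose one face of a flat ring that the distant ring B stereocentres do not bias. It is therefore placed last and put under catalyst control.

Phenol protection (21 to 20). The three phenols are carried as acetal ethers in 20. They direct metalation, tolerate organometallic reagents and leave under mild acid. Nothing is disconnected here, but the choice fixes what the later steps may use.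

Aryl–acyl bond (20 to 16 and 18, 18 to 17). In 16 the only ring hydrogen lies between two acetal oxygens, so the carbon that must carry the acyl group is the one carbon that can be metalated. The acyl group arrives as the amide 18, made in one step from the acid 17 with its stereocentre already present. Acylating before this point would place a second ketone in the molecule during the methyl addition.

C2′–methyl bond (16 to 15). The tertiary carbinol is cut back to ketone 15. A methyl nucleophile should approach the ring ketone anti to the neighbouring arylmethyl group, which gives the hydroxyl cis to the linker. This is the one ring B centre that the key step does not set.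

Linker oxidation level (15 to 13 to 11). The linker CH2 is traced back to the carbinol carbon of aldol 11 through enone 13. The extra oxygen is the price of using a stable aldehyde as the electrophile. A benzylic halide of this very electron-rich arene would be too labile to alkylate an enolate. Dehydration and conjugate reduction remove the oxygen, and the C2 centre, which becomes epimerisable, settles trans to the C3 substituent.

C5′–isopropenyl and C1′–linker bonds (11 to 8, 7 and 4). Both bonds at the enone carbons of 8 are cut at once. A chiral rhodium diphosphine catalyst transfers the isopropenyl group of 7 to the β-carbon, and the boron enolate that results is captured by aldehyde 4 at the α-carbon. Three achiral components then give all ring B carbons, the linker carbon and the arene, with the absolute configuration at C5′ set by the catalyst and the trans relationship set by approach anti to the new substituent. Cutting only one of the two bonds would leave the problem of enolising a 3-substituted cyclopentanone toward the more hindered side.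

Precursors (7 to 5 and 6; 4 to 2 to 1). Borane 7 comes from the Grignard reagent 5 and the borinic ester 6. Aldehyde 4 comes from 1 by protection to 2 and metalation–formylation at one of its two equivalent ring positions.

**Alternatives that were turned down**

Alternative 1: Ring A is cut at two bonds, C4–C5 and C1–C2, and assembled by a Claisen–Dieckmann sequence. A lithium amide base converts the β-diketone A2, which carries ring B with its silylated carbinol, into its dianion. The terminal carbon is acylated by the acid chloride of the chiral half-ester A3, and the central carbon then closes onto the methyl ester to give A1, the triethylsilyl ether of 22.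
- For: the quaternary centre is fixed in A3 before ring A exists, so no late face selection is needed. On this point the alternative is stronger than the chosen route, whose last step is its least certain.
- Against: A2 still contains the whole ring B triad, so the ring B problem is untouched and needs chemistry like steps 3 to 7 plus a homologation to the diketone.
- Against: the second γ-position of A2 is the stereogenic methine of the acyl chain, and any deprotonation there racemises it.
- Against: both carbonyl groups of A3 sit on a fully substituted carbon. The configuration of C6 is only carried over if the terminal carbon takes the acid chloride and the central carbon the ester; O-acylation or the reverse order gives the wrong isomer.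
- Comparison: two multistep fragments make the sequence longer. The chosen route offers a short, almost linear sequence in which ring B and its link to the arene are made in one operation.

Alternative 2: Ring B is cut at C1′–C2′. The keto acid A5, obtained by oxidative cleavage of the ring alkene of (S)-limonene A6, is activated at the carboxyl group. A nucleophilic amine catalyst forms an ammonium enolate that adds to the methyl ketone, and the alkoxide lactonises to the cis-fused bicyclic β-lactone A4.
- For: the C5′ centre comes from the chiral pool without a chiral catalyst.
- For: the cis ring fusion fixes the C2′ oxygen cis to the C1′ carbon by geometry. That is more secure than the facial selectivity on which step 7 depends.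
- Against: A6 is the less abundant enantiomer, and cleaving its ring alkene beside the isopropenyl group takes several steps.
- Against: the lactone carbonyl carbon is at the acid oxidation level and has no arene attached. Reaching the stage of 16 needs opening by an aryl nucleophile and full deoxygenation of an aryl ketone that is β to a tertiary alkoxide and so prone to retro-aldol cleavage.
- Comparison: the chosen key step forms the C1′–linker bond with the arene already attached and needs only removal of one hydroxyl group. It reaches 16 in six linear steps from 1.

Alternative 3: Ring B is cut at C1′–C5′. A zerovalent palladium catalyst with a C2-symmetric diphosphine ligand ionises the allylic carbonate of the acyclic β-keto ester A8, and the enolate attacks the substituted allyl terminus to close the ring to A7.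
- For: the ring closure is intramolecular, so there is no regiochemical doubt about which α-carbon is functionalised, and the acidic C1′ centre equilibrates to trans. In reliability it is about equal to the chosen key step.
- Against: A8 needs its own multistep preparation.
- Against: in A7 the ester carbon must still become a CH2 bonded to the arene, and the ketone cannot take a methyl nucleophile while the acidic β-keto ester is present. Several redox and protecting steps and a separate aryl–carbon bond formation follow.
- Comparison: the chosen route gives the arene-bearing skeleton in one pot from three purchased or one-step components.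

Key step: step 4

Remark: ring A of 22 is an enolised β-triketone, the drawn tautomer being one of several rapidly interconverting forms that count as one compound. Ring A is numbered C1 (ring ketone) to C6 (quaternary carbon), and primed locants belong to ring B.

**Route**

Step 1
Reactants: 1 2,4,6-trihydroxytoluene
Product: 2 2,4,6-tris(methoxymethoxy)toluene
Conditions: NaH, MOMCl, DMF, 0 °C → rt
Reagents that add atoms: chloromethyl methyl ether, COCCl
Why: Threefold O-alkylation of the phenoxides by the oxocarbenium-like chloro ether (Williamson-type acetal formation); the hard electrophile in a polar aprotic medium reacts at oxygen and not at ring carbon, and no stereocentre is involved.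

Step 2
Reactants: 2 2,4,6-tris(methoxymethoxy)toluene
Product: 4 2,4,6-tris(methoxymethoxy)-3-methylbenzaldehyde, via aryllithium 3 (not isolated)
Conditions: n-BuLi, TMEDA, THF, 0 °C; DMF, 0 °C → rt; aq. NH4Cl
Reagents that add atoms: N,N-dimethylformamide, CN(C)C=O
Why: Directed ortho-metalation: each of the two equivalent ring hydrogens lies between two acetal oxygens that hold lithium, so one equivalent of base gives a single aryllithium, which is formylated by the amide and released as the aldehyde on work-up.

Step 3
Reactants: 5 isopropenylmagnesium bromide; 6 9-methoxy-9-borabicyclo[3.3.1]nonane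
Product: 7 9-(prop-1-en-2-yl)-9-borabicyclo[3.3.1]nonane
Conditions: THF–pentane, −78 °C → rt; MgBr(OMe) filtered off under Ar; distillation
Reagents that add atoms: none
Why: The Grignard reagent adds to the borinic ester to give a borate that loses methoxide as MgBr(OMe), the standard preparation of B-organyl-9-borabicyclononanes; the alkenyl group is transferred unchanged.

Step 4
Reactants: 8 cyclopent-2-en-1-one; 7 9-(prop-1-en-2-yl)-9-borabicyclo[3.3.1]nonane; 4 2,4,6-tris(methoxymethoxy)-3-methylbenzaldehyde
Product: 11 (2S,3S)-2-{(R)-hydroxy[2,4,6-tris(methoxymethoxy)-3-methylphenyl]methyl}-3-(prop-1-en-2-yl)cyclopentan-1-one (anti aldol; ring substituents trans), via boron enolate 9 (not isolated), via boron aldolate 10 (not isolated)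
Conditions: [Rh(OMe)(cod)]2 (1.5 mol%), (S)-BINAP (3.3 mol%), toluene, 80 °C; 4, −78 °C → rt; HOCH2CH2NH2, Et2O
Reagents that add atoms: none
Why: Transmetalation of the isopropenyl group from 7 to the Rh–OMe complex of (S)-BINAP gives an isopropenyl complex of monovalent rhodium that inserts 8 on one enantioface; the oxa-π-allyl rhodium so formed hands its enolate to boron by reaction with a second molecule of 7, which regenerates the alkenylrhodium and leaves the regiodefined boron enolate 9 in the aprotic medium. Aldehyde 4 then adds through a closed six-membered chair transition state to give aldolate 10, and 2-aminoethanol takes the boron off to free 11. The closest known reaction type is the rhodium–BINAP asymmetric 1,4-addition of B-aryl-9-borabicyclononanes to cyclic enones with aldol capture of the boron enolate, together with rhodium–BINAP additions of alkenylboron and alkenylzirconium reagents to the same enones. No ring is closed; the two skeletal bonds C3–isopropenyl and C2–carbinol carbon are formed. C3 is set by the ligand, (S)-BINAP being chosen by analogy with its established facial sense on five- and six-membered enones, where it leads to the (S) centre with the same priority order as here. C2 is set by approach of the aldehyde to the enolate face opposite the new C3 substituent (trans), and the carbinol centre follows from the ring-fixed E enolate in the chair (anti) but is removed in steps 5 and 6. The step needs 1,4- and not 1,2-addition, transfer of the sp2 group and not of a ring B–C bond of the bicyclononane, and an enolate that does not drift to C5: rhodium secures the first, the borabicyclononane framework the second and the absence of any proton source the third.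

Step 5
Reactants: 11 (2S,3S)-2-{(R)-hydroxy[2,4,6-tris(methoxymethoxy)-3-methylphenyl]methyl}-3-(prop-1-en-2-yl)cyclopentan-1-one
Product: 13 (2E,3R)-2-{[2,4,6-tris(methoxymethoxy)-3-methylphenyl]methylidene}-3-(prop-1-en-2-yl)cyclopentan-1-one, via mesylate 12 (not isolated)
Conditions: MsCl, Et3N, CH2Cl2, 0 °C; DBU, 0 °C → rt
Reagents that add atoms: none
Why: Sulfonylation of the benzylic carbinol and base-induced β-elimination (E1cB, helped by the strongly donating aryl group) give the conjugated exocyclic enone, expected mainly as the E isomer; the carbinol and C2 centres are given up on purpose, while C3 is not acidic under these conditions and keeps its configuration (its descriptor changes to R only through the priority rules).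

Step 6
Reactants: 13 (2E,3R)-2-{[2,4,6-tris(methoxymethoxy)-3-methylphenyl]methylidene}-3-(prop-1-en-2-yl)cyclopentan-1-one
Product: 15 (2R,3S)-2-{[2,4,6-tris(methoxymethoxy)-3-methylphenyl]methyl}-3-(prop-1-en-2-yl)cyclopentan-1-one (trans), via cis ketone 14 (not isolated)
Conditions: [(Ph3P)CuH]6 (0.4 equiv), H2O (3 equiv), benzene, rt; K2CO3 (cat.), MeOH, rt
Reagents that add atoms: none
Why: Conjugate (1,4) reduction by the copper hydride cluster, which delivers hydride to the benzylic β-carbon of the enone and leaves the isolated 1,1-disubstituted alkene and the ketone alone; protonation of the copper enolate may occur from the face away from the isopropenyl group to give the cis isomer 14, and mild base equilibrates C2 through the enol to the more stable trans isomer 15.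

Step 7
Reactants: 15 (2R,3S)-2-{[2,4,6-tris(methoxymethoxy)-3-methylphenyl]methyl}-3-(prop-1-en-2-yl)cyclopentan-1-one
Product: 16 (1S,2R,3S)-1-methyl-2-{[2,4,6-tris(methoxymethoxy)-3-methylphenyl]methyl}-3-(prop-1-en-2-yl)cyclopentan-1-ol
Conditions: MeLi, CeCl3, THF, −78 °C; aq. NH4Cl
Reagents that add atoms: methyllithium, [Li]C
Why: 1,2-Addition of the organocerium reagent, which is nucleophilic but hardly basic, so the epimerisable C2 centre is not enolised; the methyl group should enter from the ketone face opposite the bulky C2 arylmethyl group, which puts the new hydroxyl cis to that group as in ring B of the target.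

Step 8
Reactants: 17 (R)-2-methylbutanoic acid
Product: 18 (R)-N-methoxy-N,2-dimethylbutanamide
Conditions: MeNHOMe·HCl, EDC·HCl, HOBt, N-methylmorpholine, CH2Cl2, 0 °C → rt
Reagents that add atoms: N,O-dimethylhydroxylamine hydrochloride, CNOC.Cl
Why: Carbodiimide-mediated amide coupling through the benzotriazolyl ester; an α-alkyl acid without an N-acyl group has no oxazolone pathway and the medium is only weakly basic, so the (R) centre is retained.

Step 9
Reactants: 16 (1S,2R,3S)-1-methyl-2-{[2,4,6-tris(methoxymethoxy)-3-methylphenyl]methyl}-3-(prop-1-en-2-yl)cyclopentan-1-ol; 18 (R)-N-methoxy-N,2-dimethylbutanamide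
Product: 20 (2R)-1-[3-{[(1R,2S,5S)-2-hydroxy-2-methyl-5-(prop-1-en-2-yl)cyclopentyl]methyl}-2,4,6-tris(methoxymethoxy)-5-methylphenyl]-2-methylbutan-1-one, via dilithio species 19 (not isolated)
Conditions: n-BuLi (2.3 equiv), THF, −20 → 0 °C; 18, −78 → 0 °C; aq. NH4Cl, −78 °C
Reagents that add atoms: none
Why: The first equivalent of base forms the tertiary alkoxide and the second removes the only ring hydrogen, which lies between two acetal oxygens (directed ortho-metalation); the aryllithium adds to the N-methoxy-N-methylamide to give a chelated tetrahedral adduct that does not collapse before the cold quench, so over-addition and base exposure of the new α-branched ketone are avoided and the alkoxide is not acylated.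

Step 10
Reactants: 20 (2R)-1-[3-{[(1R,2S,5S)-2-hydroxy-2-methyl-5-(prop-1-en-2-yl)cyclopentyl]methyl}-2,4,6-tris(methoxymethoxy)-5-methylphenyl]-2-methylbutan-1-one
Product: 21 (2R)-1-[2,4,6-trihydroxy-3-{[(1R,2S,5S)-2-hydroxy-2-methyl-5-(prop-1-en-2-yl)cyclopentyl]methyl}-5-methylphenyl]-2-methylbutan-1-one
Conditions: HCl (1 M in MeOH), 0 °C → rt
Reagents that add atoms: none
Why: Acid-catalysed methanolysis of the three aryl methoxymethyl acetals, those beside the ketone being assisted by hydrogen bonding; dilute acid at or below room temperature is chosen so that the tertiary alcohol and the isopropenyl group are not ionised, and no stereocentre is touched.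

Step 11
Reactants: 21 (2R)-1-[2,4,6-trihydroxy-3-{[(1R,2S,5S)-2-hydroxy-2-methyl-5-(prop-1-en-2-yl)cyclopentyl]methyl}-5-methylphenyl]-2-methylbutan-1-one
Product: 22 (6R)-3,5-dihydroxy-4-{[(1R,2S,5S)-2-hydroxy-2-methyl-5-(prop-1-en-2-yl)cyclopentyl]methyl}-6-methyl-6-(3-methylbut-2-en-1-yl)-2-[(2R)-2-methylbutanoyl]cyclohexa-2,4-dien-1-one
Conditions: Pd2(dba)3 (2.5 mol%), trans-N,N′-(cyclohexane-1,2-diyl)bis[2-(diphenylphosphanyl)benzamide] (7.5 mol%, the enantiomer that furnishes the (6R) product), prenyl acetate, Cs2CO3, THF, 0 °C → rt; aq. citric acid
Reagents that add atoms: 3-methylbut-2-en-1-yl acetate, CC(C)=CCOC(C)=O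
Why: Proposed new method: zerovalent palladium ionises the allylic acetate to a cationic π-prenyl complex of divalent palladium held in the chiral pocket of the diphosphine, the cesium phenoxide of 21 attacks its unsubstituted terminus through the methyl-bearing ring carbon (the less hindered of the two alkyl-substituted nucleophilic carbons; O-prenyl ethers re-ionise and drain to the C-alkylated product), and the ligand has to select the ring face so that C6 becomes R, the sense being checked in the first run; the closest known reaction types are the base-mediated dearomative C-prenylation of acylphloroglucinols and the palladium-catalysed asymmetric allylic dearomatisation of phenols and naphthols with chiral diphosphines.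

**Compound list**

1 | 2,4,6-trihydroxytoluene | Cc1c(O)cc(O)cc1O | starting material
2 | 2,4,6-tris(methoxymethoxy)toluene | Cc1c(OCOC)cc(OCOC)cc1OCOC | intermediate
3 | [2,4,6-tris(methoxymethoxy)-3-methylphenyl]lithium (formed in the flask) | [Li]c1c(OCOC)cc(OCOC)c(C)c1OCOC | intermediate
4 | 2,4,6-tris(methoxymethoxy)-3-methylbenzaldehyde | O=Cc1c(OCOC)cc(OCOC)c(C)c1OCOC | intermediate
5 | isopropenylmagnesium bromide | C=C(C)[Mg]Br | starting material
6 | 9-methoxy-9-borabicyclo[3.3.1]nonane | COB1C2CCCC1CCC2 | starting material
7 | 9-(prop-1-en-2-yl)-9-borabicyclo[3.3.1]nonane | C=C(C)B1C2CCCC1CCC2 | intermediate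
8 | cyclopent-2-en-1-one | O=C1C=CCC1 | starting material
9 | 9-{[(3S)-3-(prop-1-en-2-yl)cyclopent-1-en-1-yl]oxy}-9-borabicyclo[3.3.1]nonane (boron enolate, formed in the flask) | C=C(C)[C@H]1CCC(OB2C3CCCC2CCC3)=C1 | intermediate
10 | O-(9-borabicyclo[3.3.1]nonan-9-yl) derivative of 11 at the carbinol oxygen (boron aldolate, formed in the flask) | C=C(C)[C@H]1CCC(=O)[C@@H]1[C@@H](OB2C3CCCC2CCC3)c2c(OCOC)cc(OCOC)c(C)c2OCOC | intermediate
11 | (2S,3S)-2-{(R)-hydroxy[2,4,6-tris(methoxymethoxy)-3-methylphenyl]methyl}-3-(prop-1-en-2-yl)cyclopentan-1-one | C=C(C)[C@H]1CCC(=O)[C@@H]1[C@@H](O)c1c(OCOC)cc(OCOC)c(C)c1OCOC | intermediate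
12 | (R)-[(1S,5S)-2-oxo-5-(prop-1-en-2-yl)cyclopentyl][2,4,6-tris(methoxymethoxy)-3-methylphenyl]methyl methanesulfonate (formed in the flask) | C=C(C)[C@H]1CCC(=O)[C@@H]1[C@@H](OS(C)(=O)=O)c1c(OCOC)cc(OCOC)c(C)c1OCOC | intermediate
13 | (2E,3R)-2-{[2,4,6-tris(methoxymethoxy)-3-methylphenyl]methylidene}-3-(prop-1-en-2-yl)cyclopentan-1-one | C=C(C)[C@H]1CCC(=O)/C1=C/c1c(OCOC)cc(OCOC)c(C)c1OCOC | intermediate
14 | (2S,3S)-2-{[2,4,6-tris(methoxymethoxy)-3-methylphenyl]methyl}-3-(prop-1-en-2-yl)cyclopentan-1-one (cis, formed in the flask) | C=C(C)[C@H]1CCC(=O)[C@H]1Cc1c(OCOC)cc(OCOC)c(C)c1OCOC | intermediate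
15 | (2R,3S)-2-{[2,4,6-tris(methoxymethoxy)-3-methylphenyl]methyl}-3-(prop-1-en-2-yl)cyclopentan-1-one (trans) | C=C(C)[C@H]1CCC(=O)[C@@H]1Cc1c(OCOC)cc(OCOC)c(C)c1OCOC | intermediate
16 | (1S,2R,3S)-1-methyl-2-{[2,4,6-tris(methoxymethoxy)-3-methylphenyl]methyl}-3-(prop-1-en-2-yl)cyclopentan-1-ol | C=C(C)[C@H]1CC[C@](C)(O)[C@@H]1Cc1c(OCOC)cc(OCOC)c(C)c1OCOC | intermediate
17 | (R)-2-methylbutanoic acid | CC[C@@H](C)C(=O)O | starting material
18 | (R)-N-methoxy-N,2-dimethylbutanamide | CC[C@@H](C)C(=O)N(C)OC | intermediate
19 | lithium (1S,2R,3S)-2-{[3-lithio-2,4,6-tris(methoxymethoxy)-5-methylphenyl]methyl}-1-methyl-3-(prop-1-en-2-yl)cyclopentan-1-olate (formed in the flask) | C=C(C)[C@H]1CC[C@](C)(O[Li])[C@@H]1Cc1c(OCOC)c([Li])c(OCOC)c(C)c1OCOC | intermediate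
20 | (2R)-1-[3-{[(1R,2S,5S)-2-hydroxy-2-methyl-5-(prop-1-en-2-yl)cyclopentyl]methyl}-2,4,6-tris(methoxymethoxy)-5-methylphenyl]-2-methylbutan-1-one | C=C(C)[C@H]1CC[C@](C)(O)[C@@H]1Cc1c(OCOC)c(C(=O)[C@H](C)CC)c(OCOC)c(C)c1OCOC | intermediate
21 | (2R)-1-[2,4,6-trihydroxy-3-{[(1R,2S,5S)-2-hydroxy-2-methyl-5-(prop-1-en-2-yl)cyclopentyl]methyl}-5-methylphenyl]-2-methylbutan-1-one | C=C(C)[C@H]1CC[C@](C)(O)[C@@H]1Cc1c(O)c(C(=O)[C@H](C)CC)c(O)c(C)c1O | intermediate
22 | (6R)-3,5-dihydroxy-4-{[(1R,2S,5S)-2-hydroxy-2-methyl-5-(prop-1-en-2-yl)cyclopentyl]methyl}-6-methyl-6-(3-methylbut-2-en-1-yl)-2-[(2R)-2-methylbutanoyl]cyclohexa-2,4-dien-1-one | C=C(C)[C@H]1CC[C@](C)(O)[C@@H]1CC1=C(O)[C@@](C)(CC=C(C)C)C(=O)C(C(=O)[C@H](C)CC)=C1O | target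

**Step count and least certain steps**

Total: 11 steps. Longest linear sequence: 9 steps (1, 2, 4, 5, 6, 7, 9, 10, 11) from 1 to 22; steps 3 and 8 are one-step branches.

Step 11 (labelled as a new method). The most likely failure is poor facial selectivity at the methyl-bearing carbon. The two ring faces differ only through substituents that are meta to the reacting carbon, and ring B is too far away to help. Alkylation at the linker-bearing carbon, on oxygen, or a second prenylation may also compete. Fallback by known chemistry: 21 is treated with prenyl bromide and NaOMe in MeOH at 0 °C, the classical base-mediated dearomative C-prenylation of acylphloroglucinols, without any attempt at face control. This should give 22 together with its C6 epimer F1. The two are diastereomers because of ring B and would be separated by preparative HPLC. The fallback sets out from 21 and comes back at 22.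

Step 4 (key step). The α-branched alkenyl group may be transferred from boron to rhodium too slowly, so that conversion stays low. Alternatively the hindered, electron-rich aldehyde may capture the boron enolate slowly and reversibly, so that the regiodefined enolate is lost on warming. Fallback under substrate control:
- Grignard reagent 5 is added with CuI and PBu3 in THF at −78 °C to purchased (R)-4-[(tert-butyldimethylsilyl)oxy]cyclopent-2-en-1-one F2, anti to the silyloxy group, and the enolate is captured by 4 to give the silyloxy aldol F3.
- MsCl, Et3N and DMAP at 0 °C dehydrate it to the arylidene ketone F4.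
- [(Ph3P)CuH]6 in wet benzene reduces the exocyclic enone to the silyloxy ketone F5.
- Brief treatment with DBU at room temperature eliminates silanol to give cyclopentenone F6 and sets the arylmethyl carbon trans.
- A second reduction with [(Ph3P)CuH]6 gives 15.

This fallback sets out from 4 and 5 and comes back at 15.

Step 6. The two ortho substituents of the twisted aryl group shield the β-carbon, so hydride delivery from the bulky copper cluster may be slow or may turn to 1,2-reduction. Fallback: the mode of reduction is changed from hydride transfer to electron transfer. 13 is reduced with SmI2 in THF–MeOH at −78 °C, followed by the same base equilibration. It sets out from 13 and comes back at 15 without a new compound.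

Step 7. The face anti to the arylmethyl group is the one flanked by the isopropenyl group, so facial selectivity may be insufficient and some C2′ epimer may form. Fallback: 15 is treated with dimethylsulfonium methylide (Me3SI, KN(SiMe3)2, THF, 0 °C) to give the spiro-epoxide F7. The bulkier ylide should discriminate the faces more strongly, and any epimeric epoxide can be removed at this stage. LiEt3BH then opens the epoxide at its CH2 carbon. The fallback sets out from 15 and comes back at 16.

Step 9. The hindered aryllithium may act as a base toward the α-branched amide, returning 16 and eroding the amide stereocentre, or may add too slowly. Lateral or allylic lithiation may also compete. Fallback: 18 is reduced with LiAlH4 at −78 °C to (R)-2-methylbutanal F8, which is used at once. Dianion 19 is added to it at −78 °C to give the benzylic carbinol F9, which is oxidised with Dess–Martin periodinane (NaHCO3, CH2Cl2). The fallback sets out from 16 and 18 and comes back at 20.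

Step 10. Acid may ionise the tertiary alcohol or protonate the isopropenyl group, with capture by a freed ortho phenol to give a cyclic ether, or with elimination. The third acetal, flanked on both sides and not hydrogen-bonded, may also cleave slowly. Fallback: the mechanism is changed from protic hydrolysis to silyl transfer under buffered aprotic conditions. 20 is treated with TMSOTf and 2,2′-bipyridyl in CH3CN at 0 °C to give the persilylated compound F10, which is desilylated with K2CO3 in MeOH. The fallback sets out from 20 and comes back at 21.

**Further compounds**

F1 | step 11 | C6 epimer of 22, (6S)-3,5-dihydroxy-4-{[(1R,2S,5S)-2-hydroxy-2-methyl-5-(prop-1-en-2-yl)cyclopentyl]methyl}-6-methyl-6-(3-methylbut-2-en-1-yl)-2-[(2R)-2-methylbutanoyl]cyclohexa-2,4-dien-1-one | C=C(C)[C@H]1CC[C@](C)(O)[C@@H]1CC1=C(O)[C@](C)(CC=C(C)C)C(=O)C(C(=O)[C@H](C)CC)=C1O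
F2 | step 4 | (R)-4-[(tert-butyldimethylsilyl)oxy]cyclopent-2-en-1-one (purchased) | O=C1C=C[C@H](O[Si](C)(C)C(C)(C)C)C1
F3 | step 4 | (2S,3S,4R)-4-[(tert-butyldimethylsilyl)oxy]-2-{hydroxy[2,4,6-tris(methoxymethoxy)-3-methylphenyl]methyl}-3-(prop-1-en-2-yl)cyclopentan-1-one (carbinol epimers) | C=C(C)[C@H]1[C@H](O[Si](C)(C)C(C)(C)C)CC(=O)[C@@H]1C(O)c1c(OCOC)cc(OCOC)c(C)c1OCOC
F4 | step 4 | (2E,3R,4R)-4-[(tert-butyldimethylsilyl)oxy]-2-{[2,4,6-tris(methoxymethoxy)-3-methylphenyl]methylidene}-3-(prop-1-en-2-yl)cyclopentan-1-one | C=C(C)[C@H]1[C@H](O[Si](C)(C)C(C)(C)C)CC(=O)/C1=C/c1c(OCOC)cc(OCOC)c(C)c1OCOC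
F5 | step 4 | (2R,3S,4R)-4-[(tert-butyldimethylsilyl)oxy]-2-{[2,4,6-tris(methoxymethoxy)-3-methylphenyl]methyl}-3-(prop-1-en-2-yl)cyclopentan-1-one | C=C(C)[C@H]1[C@H](O[Si](C)(C)C(C)(C)C)CC(=O)[C@@H]1Cc1c(OCOC)cc(OCOC)c(C)c1OCOC
F6 | step 4 | (4S,5R)-5-{[2,4,6-tris(methoxymethoxy)-3-methylphenyl]methyl}-4-(prop-1-en-2-yl)cyclopent-2-en-1-one | C=C(C)[C@H]1C=CC(=O)[C@@H]1Cc1c(OCOC)cc(OCOC)c(C)c1OCOC
F0 | step 6 | none | none
F7 | step 7 | 4-{[2,4,6-tris(methoxymethoxy)-3-methylphenyl]methyl}-5-(prop-1-en-2-yl)-1-oxaspiro[2.4]heptane, epoxide oxygen cis to the arylmethyl group and trans to the isopropenyl group | C=C(C)[C@H]1CC[C@@]2(CO2)[C@@H]1Cc1c(OCOC)cc(OCOC)c(C)c1OCOC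
F8 | step 9 | (R)-2-methylbutanal | CC[C@@H](C)C=O
F9 | step 9 | (2R)-1-[3-{[(1R,2S,5S)-2-hydroxy-2-methyl-5-(prop-1-en-2-yl)cyclopentyl]methyl}-2,4,6-tris(methoxymethoxy)-5-methylphenyl]-2-methylbutan-1-ol (carbinol epimers) | C=C(C)[C@H]1CC[C@](C)(O)[C@@H]1Cc1c(OCOC)c(C(O)[C@H](C)CC)c(OCOC)c(C)c1OCOC
F10 | step 10 | tetrakis(trimethylsilyl) ether of 21 (three aryl oxygens and the tertiary carbinol oxygen) | C=C(C)[C@H]1CC[C@](C)(O[Si](C)(C)C)[C@@H]1Cc1c(O[Si](C)(C)C)c(C(=O)[C@H](C)CC)c(O[Si](C)(C)C)c(C)c1O[Si](C)(C)C
A1 | alternative 1 | triethylsilyl ether of 22 at the C2′ oxygen | C=C(C)[C@H]1CC[C@](C)(O[Si](CC)(CC)CC)[C@@H]1CC1=C(O)[C@@](C)(CC=C(C)C)C(=O)C(C(=O)[C@H](C)CC)=C1O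
A2 | alternative 1 | (6R)-6-methyl-1-[(1R,2S,5S)-2-methyl-5-(prop-1-en-2-yl)-2-(triethylsilyloxy)cyclopentyl]octane-3,5-dione | C=C(C)[C@H]1CC[C@](C)(O[Si](CC)(CC)CC)[C@@H]1CCC(=O)CC(=O)[C@H](C)CC
A3 | alternative 1 | methyl (2S)-2-(chlorocarbonyl)-2,5-dimethylhex-4-enoate | O=C(Cl)[C@@](C)(CC=C(C)C)C(=O)OC
A4 | alternative 2 | cis-fused 5-methyl-2-(prop-1-en-2-yl)-6-oxabicyclo[3.2.0]heptan-7-one, isopropenyl trans to the lactone carbonyl carbon | C=C(C)[C@H]1CC[C@]2(C)OC(=O)[C@H]12
A5 | alternative 2 | (3S)-6-oxo-3-(prop-1-en-2-yl)heptanoic acid | C=C(C)[C@H](CC(=O)O)CCC(C)=O
A6 | alternative 2 | (S)-limonene | CC1=CC[C@H](CC1)C(C)=C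
A7 | alternative 3 | methyl (1R,5S)-2-oxo-5-(prop-1-en-2-yl)cyclopentane-1-carboxylate (trans) | C=C(C)[C@H]1CCC(=O)[C@@H]1C(=O)OC
A8 | alternative 3 | methyl (6E)-8-[(methoxycarbonyl)oxy]-7-methyl-3-oxooct-6-enoate | COC(=O)CC(=O)CC/C=C(\C)COC(=O)OC
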